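## Retrosynthetic overview

1. Ring C is closed last. The C3–C4 bond is made by a chiral carbene that turns the ring-A aldehyde into an acyl anion equivalent, which adds to an o-quinone methide unveiled from ring B. This one step sets C3 and frees the 2'-OH.
2. The o-quinone methide precursor (aryl silyl ether plus benzylic acetate) comes from O1–C2 bond formation: the ring-A salicylaldehyde phenoxide opens a ring-B aryl oxirane, then acetylation.
3. Ring-A piece: Stille prenylation of 5-bromo-2-hydroxy-4-methoxybenzaldehyde. Ring-B piece: silylation and sulfur-ylide epoxidation of 2-hydroxy-4-methoxybenzaldehyde.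
4. Rings A and B are bought as arenes; ring C is the only ring formed.

Assumption: the target SMILES reads as (3S). The facial sense of the aminoindanol triazolium catalyst on an o-quinone methide acceptor is not established, so the (5aR,10bS) catalyst is written and its equally available mirror image is used if the first run gives (3R). Compounds 6–9 are used as racemates because their stereocentre becomes planar in step 5.

## Route

Step 1
Reactants: 1 5-bromo-2-hydroxy-4-methoxybenzaldehyde; 2 tributyl(3-methylbut-2-en-1-yl)stannane
Product: 3 2-hydroxy-4-methoxy-5-(3-methylbut-2-en-1-yl)benzaldehyde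
Conditions: Pd(PPh3)4 (5 mol%), DMF, 100 °C
Reagents that add atoms: none
Why: Stille cross-coupling in which zerovalent palladium inserts into the C–Br bond, the allylstannane transmetalates and reductive elimination at the unsubstituted allyl terminus gives the linear prenyl arene, with free phenol and aldehyde tolerated.

Step 2
Reactants: 4 2-hydroxy-4-methoxybenzaldehyde
Product: 5 4-methoxy-2-[(triisopropylsilyl)oxy]benzaldehyde
Conditions: NaH, THF, 0 °C; then TIPSCl, 0 °C → rt
Reagents that add atoms: triisopropylsilyl chloride, CC(C)[Si](Cl)(C(C)C)C(C)C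
Why: O-silylation of the sodium phenoxide, with the bulky TIPS group chosen because it resists migration and cleavage in steps 3 and 4 yet is removed by fluoride in step 5.

Step 3
Reactants: 5 4-methoxy-2-[(triisopropylsilyl)oxy]benzaldehyde
Product: 6 rac-2-{4-methoxy-2-[(triisopropylsilyl)oxy]phenyl}oxirane
Conditions: Me3S+ I− (1.3 equiv), n-BuLi (1.2 equiv), THF, −10 °C → rt; filtration through basic alumina, used at once
Reagents that add atoms: trimethylsulfonium iodide, C[S+](C)C.[I-]
Why: Corey–Chaykovsky epoxidation, in which dimethylsulfonium methylide adds to the aldehyde and the alkoxide displaces dimethyl sulfide; the racemic centre is of no consequence.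

Step 4
Reactants: 3 2-hydroxy-4-methoxy-5-(3-methylbut-2-en-1-yl)benzaldehyde; 6 rac-2-{4-methoxy-2-[(triisopropylsilyl)oxy]phenyl}oxirane
Product: 8 rac-2-[2-formyl-5-methoxy-4-(3-methylbut-2-en-1-yl)phenoxy]-1-{4-methoxy-2-[(triisopropylsilyl)oxy]phenyl}ethyl acetate, via benzylic alcohol 7 (not isolated)
Conditions: 6 (1.0 equiv), 3 (1.2 equiv), Cs2CO3 (0.2 equiv), DMF, 70 °C; then Ac2O, Et3N, DMAP (cat.), 0 °C → rt
Reagents that add atoms: acetic anhydride, CC(=O)OC(C)=O
Why: Base-catalysed SN2 opening of the epoxide at its unhindered terminal carbon by the phenoxide of 3 (the ortho OTIPS group shields the benzylic carbon and the excess phenol protonates the alkoxide before silyl migration), followed by DMAP-catalysed acetylation in the same pot.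

Step 5
Reactants: 8 rac-2-[2-formyl-5-methoxy-4-(3-methylbut-2-en-1-yl)phenoxy]-1-{4-methoxy-2-[(triisopropylsilyl)oxy]phenyl}ethyl acetate
Product: 11 (3S)-3-(2-hydroxy-4-methoxyphenyl)-7-methoxy-6-(3-methylbut-2-en-1-yl)-2,3-dihydro-4H-chromen-4-one, via phenol acetate 9 (not isolated), via o-quinone methide 10 (not isolated)
Conditions: (5aR,10bS)-2-(pentafluorophenyl)-5a,10b-dihydro-4H,6H-indeno[2,1-b][1,2,4]triazolo[4,3-d][1,4]oxazin-2-ium tetrafluoroborate (20 mol%), CsF (1.2 equiv), 18-crown-6 (1.2 equiv), 4 Å MS, THF (0.02 M), −20 → 0 °C; then AcOH quench at −20 °C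
Reagents that add atoms: none
Why: Proposed new method: fluoride removes the aryl TIPS group and the phenoxide 9 expels acetate to give the planar (E)-o-quinone methide 10, a vinylogous enone whose exocyclic carbon is attacked 6-exo by the Breslow intermediate (acyl anion equivalent) formed from the ring-A aldehyde and the chiral triazolylidene; the fused indane of the catalyst blocks one face so that C3 is set (S) in the C–C bond-forming event, rearomatisation to the 2'-phenol makes the addition irreversible, and the racemic centre of 8 is erased so the process is stereoconvergent; the closest known reactions are the thiazolium-catalysed intermolecular acylation of fluoride-generated o-quinone methides by aldehydes and the aminoindanol-triazolium-catalysed enantioselective intramolecular Stetter reaction of salicylaldehyde-tethered Michael acceptors to 3-substituted chroman-4-ones.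

## Compound list

1 | 5-bromo-2-hydroxy-4-methoxybenzaldehyde | O=Cc1cc(Br)c(OC)cc1O | starting material
2 | tributyl(3-methylbut-2-en-1-yl)stannane | CCCC[Sn](CCCC)(CCCC)CC=C(C)C | starting material
3 | 2-hydroxy-4-methoxy-5-(3-methylbut-2-en-1-yl)benzaldehyde | O=Cc1cc(CC=C(C)C)c(OC)cc1O | intermediate
4 | 2-hydroxy-4-methoxybenzaldehyde | O=Cc1ccc(OC)cc1O | starting material
5 | 4-methoxy-2-[(triisopropylsilyl)oxy]benzaldehyde | O=Cc1ccc(OC)cc1O[Si](C(C)C)(C(C)C)C(C)C | intermediate
6 | rac-2-{4-methoxy-2-[(triisopropylsilyl)oxy]phenyl}oxirane | COc1ccc(C2CO2)c(O[Si](C(C)C)(C(C)C)C(C)C)c1 | intermediate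
7 | rac-2-(2-hydroxy-2-{4-methoxy-2-[(triisopropylsilyl)oxy]phenyl}ethoxy)-4-methoxy-5-(3-methylbut-2-en-1-yl)benzaldehyde | O=Cc1cc(CC=C(C)C)c(OC)cc1OCC(O)c1ccc(OC)cc1O[Si](C(C)C)(C(C)C)C(C)C | intermediate (not isolated)
8 | rac-2-[2-formyl-5-methoxy-4-(3-methylbut-2-en-1-yl)phenoxy]-1-{4-methoxy-2-[(triisopropylsilyl)oxy]phenyl}ethyl acetate | O=Cc1cc(CC=C(C)C)c(OC)cc1OCC(OC(C)=O)c1ccc(OC)cc1O[Si](C(C)C)(C(C)C)C(C)C | intermediate
9 | rac-2-[2-formyl-5-methoxy-4-(3-methylbut-2-en-1-yl)phenoxy]-1-(2-hydroxy-4-methoxyphenyl)ethyl acetate (present as its cesium phenoxide) | O=Cc1cc(CC=C(C)C)c(OC)cc1OCC(OC(C)=O)c1ccc(OC)cc1O | intermediate (not isolated)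
10 | 2-{[(2E)-2-(4-methoxy-6-oxocyclohexa-2,4-dien-1-ylidene)ethyl]oxy}-4-methoxy-5-(3-methylbut-2-en-1-yl)benzaldehyde | O=Cc1cc(CC=C(C)C)c(OC)cc1OC/C=C1\C=CC(OC)=CC1=O | intermediate (not isolated)
11 | (3S)-3-(2-hydroxy-4-methoxyphenyl)-7-methoxy-6-(3-methylbut-2-en-1-yl)-2,3-dihydro-4H-chromen-4-one | COc1ccc([C@H]2COc3cc(OC)c(CC=C(C)C)cc3C2=O)c(O)c1 | target

## Step count and risks

Total step count: 5 (the one-pot opening and acetylation counted as one).
Longest linear sequence: 4 steps (4 → 5 → 6 → 8 → 11).
C3 is the only stereocentre. It is set in the final step and meets only a cold acidic quench afterwards.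

Steps most likely to fail, in order of risk:

**Step 5.** The quinone methide 10 may tautomerise to a vinylphenol or trap the carbene before the ring closes, and the enantiomeric excess may be low or erode through enolisation of the product. The fallback sets out from 8 and comes back at 11, separating bond formation from stereocontrol. Compound 8 is cyclised with an achiral thiazolylidene (3-benzyl-5-(2-hydroxyethyl)-4-methylthiazolium chloride, CsF, 18-crown-6, CH2Cl2), the catalyst class proven for acylation of o-quinone methides. This gives the racemic isoflavanone rac-3-(2-hydroxy-4-methoxyphenyl)-7-methoxy-6-(3-methylbut-2-en-1-yl)-2,3-dihydro-4H-chromen-4-one F1. Phenol and ketone are silylated together (TMSOTf, Et3N, CH2Cl2, 0 °C) to the bis-silyl enol ether {[7-methoxy-3-{4-methoxy-2-[(trimethylsilyl)oxy]phenyl}-6-(3-methylbut-2-en-1-yl)-2H-chromen-4-yl]oxy}trimethylsilane F2. Catalytic enantioselective protonation of F2 (BINOL-derived N-triflyl thiophosphoramide, 5 mol%, phenol as stoichiometric proton source, toluene), followed by citric acid in methanol to free the aryl silyl ether, delivers 11.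

**Step 4.** The electron-rich epoxide may be opened partly at the benzylic carbon, the hindered salicylaldehyde phenoxide may react slowly, and the silyl group may migrate to the new alkoxide. The fallback sets out from 6 (with 3) and comes back at 8, using the electronic bias of the epoxide instead of opposing it. Compound 6 is opened with acetic acid (AcOH, CH2Cl2, 0 °C) at the benzylic carbon to give rac-2-hydroxy-1-{4-methoxy-2-[(triisopropylsilyl)oxy]phenyl}ethyl acetate F3. The aryl ether is then made by Mitsunobu reaction of its primary alcohol with the acidic phenol 3 (PPh3, DIAD, THF, 0 °C), which gives 8 directly.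

**Step 3.** The alkoxide formed on ylide addition sits next to the aryl silyl ether, and the electron-rich styrene oxide 6 may not survive isolation. The fallback sets out from 5 and comes back at 6, which is then formed only in the flask of step 4. Chloromethyllithium (ICH2Cl, MeLi·LiBr, THF, −78 °C, AcOH quench at −78 °C) is added to 5 to give the chromatography-stable chlorohydrin rac-2-chloro-1-{4-methoxy-2-[(triisopropylsilyl)oxy]phenyl}ethanol F4. F4 is charged to step 4 with 1.2 equiv Cs2CO3, closes to 6 in situ and is opened by the phenoxide of 3 as before.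

## Further compounds

F1 | step 5 | rac-3-(2-hydroxy-4-methoxyphenyl)-7-methoxy-6-(3-methylbut-2-en-1-yl)-2,3-dihydro-4H-chromen-4-one | COc1ccc(C2COc3cc(OC)c(CC=C(C)C)cc3C2=O)c(O)c1
F2 | step 5 | {[7-methoxy-3-{4-methoxy-2-[(trimethylsilyl)oxy]phenyl}-6-(3-methylbut-2-en-1-yl)-2H-chromen-4-yl]oxy}trimethylsilane | COc1ccc(C2=C(O[Si](C)(C)C)c3cc(CC=C(C)C)c(OC)cc3OC2)c(O[Si](C)(C)C)c1
F3 | step 4 | rac-2-hydroxy-1-{4-methoxy-2-[(triisopropylsilyl)oxy]phenyl}ethyl acetate | COc1ccc(C(CO)OC(C)=O)c(O[Si](C(C)C)(C(C)C)C(C)C)c1
F4 | step 3 | rac-2-chloro-1-{4-methoxy-2-[(triisopropylsilyl)oxy]phenyl}ethanol | COc1ccc(C(O)CCl)c(O[Si](C(C)C)(C(C)C)C(C)C)c1
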